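**Assumption (remark on the chemistry):** the enol ether 11, 1-methoxy-4-(1-methoxyethenyl)benzene, is taken as a purchasable reagent; where it is not stocked it is one methylenation step from methyl 4-methoxybenzoate.

## The problem

Heveaflavone (20) is 7,7'',4'''-tri-O-methylamentoflavone: two apigenin-type flavones joined by one bond between C3' (benzene ring B of unit 1, ortho to the 4'-OH) and C8'' (ring A of unit 2, between the 7''-OMe and the ring oxygen O1''). The bond is flanked by three ortho substituents, and both of its carbons are nucleophilic positions (a phenol ortho carbon and a phloroglucinol carbon), so neither is a natural electrophile. C8'' must also be told from C6'', since both flank O7'', and any route that closes the pyranone of unit 2 onto a preformed 3-aryl-phloroglucinol ketone meets the same choice again as 6-aryl against 8-aryl closure. Of the six oxygens on the aromatic rings, three are methylated (O7, O7'', O4''') and three are free (O5, O5'', O4'); the peri-hydroxyls O5 and O5'' differ from O7 and O7'' through their hydrogen bond to C4=O and C4''=O, but O4' and O4''' must be told apart from the start. The target SMILES carries no stereodescriptor, and the tri-ortho-substituted axis is treated as configurationally labile, so there is no stereocentre to set. The groups at risk are the γ-pyranone rings (opened by hydroxide and hard nucleophiles), the electron-rich rings A (attacked at C6 and C8 by electrophiles) and the benzyl ether chosen for O4'. The feature that makes the key step possible is that each ring A (C4a–C5–C6–C7–C8–C8a and C4a''–C5''–C6''–C7''–C8''–C8a'') is a phloroglucinol ring fused to a γ-pyranone, in which C8 and C8'' are bonded to the fusion carbons C8a and C8a'' that carry the pyranone oxygen and C5–C6–C7 and C5''–C6''–C7'' each form a malonyl unit. Removing the two malonyl units leaves a bis(γ-pyranone) in which C8 is a methyl group and C8'' is the benzylic CH2 of an arylmethyl group, so that the crowded biaryl bond C3'–C8'' is an ordinary aryl–CH2 bond in the precursor.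

## Retrosynthesis

**20 back to 18.** The benzyl ether 19 gives 20 by hydrogenolysis, and 19 comes from the tetraol 18 by methylation of the two non-chelated hydroxyls O7 and O7''. The methylation pattern of the target is the one a 5,7,5'',7''-tetraol gives by itself under mild base, so no protecting group is needed for O5 and O5''. O4''' is methylated from the start and O4' is benzylated from the start.

**18 back to 14 and two molecules of malonyl dichloride 15 (key disconnection).** In each ring A the bonds C4a–C5 and C7–C8 (C4a''–C5'' and C7''–C8'') are cut and C5–C6–C7 is removed as a malonyl unit, so that one molecule of 15 is needed for each ring A. Against a cut of the biaryl bond this has three advantages. No biaryl coupling is needed. The aryl group can only end on C8'', because the lateral carbon of 14 is bonded to the pyranone carbon that already carries O1''. Four C–C bonds and two benzene rings are formed in one operation. The precursor 14 has two rings and four oxygens fewer and no phenol. The forward reaction must acylate each alkyl-4-pyranone at its lateral carbon and at the ring CH next to the alkyl-bearing carbon (the later C4a and C4a''), which is a C,C-[3+3] annulation.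

**14 back to 10 and 11.** The pyranone of unit 2 is cut at O1''–C2'' and C3''–C4''. Forward, the dioxinone 10 loses acetone on heating to give the acylketene 12, which adds the enol ether 11 in a hetero-Diels–Alder reaction; loss of methanol from 13 gives the pyranone. This is preferred to building an open 1,3,5-triketone with strong base, because 10 carries an acidic benzylic CH2 and a second pyranone.

**10 back to 6 and 9.** The bond C3'–CH2 (the later C3'–C8'') is cut. Forward, it is made by palladium-catalysed γ-arylation of the silyl dienolate 9 with the aryl bromide 6. The bond that is the hardest one in the target is made here between an aryl carbon and an unhindered primary carbon, and the product is directly the masked acylketene needed for the next step.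

**6 back to 1, 3 and 7.** The pyranone of unit 1 comes from the triketone 5 by cyclodehydration. 5 comes from the ester 2 by aroylation of the 1,3-dianion 4 of pentane-2,4-dione 3. 2 is the benzyl ether of commercial 1. The dienolate 9 comes from commercial dioxinone 7 through its lithium dienolate 8.

## Roads not taken

Alternative 1: the obvious cut is the biaryl bond C3'–C8'' between two finished flavones. The forward key step is a Suzuki–Miyaura coupling of the 8-iodide A1 with the 3'-boronate A2 to give A3, followed by cleavage of the peri methyl ethers and the isopropyl ether. Each partner needs its own flavone synthesis and a halogenation or borylation. The iodination is directed to C8 only when O5'' is methylated, so both peri-hydroxyls are masked and unmasked again. The coupling has to form a bond with three ortho substituents from a boronate that is prone to protodeboronation. The chosen plan makes the same bond at an unhindered sp3 carbon and forms both rings A in one step.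

Alternative 2: a biomimetic cut of the same bond, with the two carbons of like polarity joined by oxidative cross-coupling of genkwanin A4 and 7,4'-di-O-methylapigenin A5, which would give 20 in one step. The phenol of A4 is conjugated to the pyranone and hard to oxidise. Its phenoxyl radical is delocalised over O4', C3' and C1'. A5 offers C6'', C8'' and C3'' as well as its own O5''-H. Homo-coupling and C–O coupling compete, and nothing in either partner tells C8'' from C6''; a temporary bridge from O4' to O7'' would reach both. In the chosen plan the regiochemistry follows from connectivity.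

Alternative 3: ring A of unit 2 built by a Danheiser benzannulation of the aryl ynol ether A6 with 3-ethoxycyclobutenone A7. This would give the phenol A8 with the three oxygens differentiated by construction (free OH at the later C8a'', OMe at C7'', OEt at C5''). It builds only one of the two rings A. C4a'' must then be acylated ortho to the free hydroxyl in competition with C6'', the pyranone of unit 2 and the whole chromone of unit 1 remain to be made, the ethyl ether has to be cleaved, and A6 itself needs several steps. The route would be roughly half as long again as the chosen one.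

Key step: step 7

## Route

Step 1
Reactants: 1 methyl 3-bromo-4-hydroxybenzoate
Product: 2 methyl 4-(benzyloxy)-3-bromobenzoate
Conditions: BnBr, K2CO3, DMF, 60 °C
Reagents that add atoms: benzyl bromide, BrCc1ccccc1
Why: Williamson ether synthesis on the only acidic hydroxyl; the benzyl group marks O4' as the one oxygen to be freed at the end.

Step 2
Reactants: 2 methyl 4-(benzyloxy)-3-bromobenzoate; 3 pentane-2,4-dione
Product: 5 1-[4-(benzyloxy)-3-bromophenyl]hexane-1,3,5-trione, via 1,3-dilithio pentane-2,4-dione 4 (not isolated)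
Conditions: 3 (2.5 equiv), LiN(i-Pr)2 (LDA, 5 equiv), THF, 0 °C; then 2, 0 °C to rt; aq. HCl
Reagents that add atoms: none
Why: Claisen-type aroylation of a β-diketone 1,3-dianion, which reacts at its more basic terminal carbon; the ester has no α-hydrogen, and excess dianion covers deprotonation of the product.

Step 3
Reactants: 5 1-[4-(benzyloxy)-3-bromophenyl]hexane-1,3,5-trione
Product: 6 2-[4-(benzyloxy)-3-bromophenyl]-6-methyl-4H-pyran-4-one
Conditions: p-TsOH·H2O (cat.), toluene, reflux, Dean–Stark
Reagents that add atoms: none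
Why: acid-catalysed cyclodehydration of a 1,3,5-triketone to the γ-pyranone; only one pyranone can form.

Step 4
Reactants: 7 2,2,6-trimethyl-4H-1,3-dioxin-4-one
Product: 9 [(2,2-dimethyl-4-methylidene-4H-1,3-dioxin-6-yl)oxy]trimethylsilane, via lithium dienolate 8 (not isolated)
Conditions: LiN(i-Pr)2 (LDA), THF, −78 °C; then TMSCl, −78 °C to 0 °C
Reagents that add atoms: chlorotrimethylsilane, C[Si](C)(C)Cl
Why: γ-deprotonation of the vinylogous ester and O-silylation give the silyl dienol ether, a standard masked acetoacetate γ-anion.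

Step 5
Reactants: 6 2-[4-(benzyloxy)-3-bromophenyl]-6-methyl-4H-pyran-4-one; 9 [(2,2-dimethyl-4-methylidene-4H-1,3-dioxin-6-yl)oxy]trimethylsilane
Product: 10 6-{[2-(benzyloxy)-5-(6-methyl-4-oxo-4H-pyran-2-yl)phenyl]methyl}-2,2-dimethyl-4H-1,3-dioxin-4-one
Conditions: Pd(dba)2 (cat.), P(t-Bu)3 (cat.), ZnF2 (0.5 equiv), DMF, 70 °C; 9 in excess
Reagents that add atoms: none
Why: palladium-catalysed γ-arylation of a silyl dienolate (vinylogous α-arylation); fluoride transfers the dienolate to the arylpalladium bromide, and reductive elimination at the unhindered terminal carbon keeps the dioxinone conjugated.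

Step 6
Reactants: 10 6-{[2-(benzyloxy)-5-(6-methyl-4-oxo-4H-pyran-2-yl)phenyl]methyl}-2,2-dimethyl-4H-1,3-dioxin-4-one; 11 1-methoxy-4-(1-methoxyethenyl)benzene
Product: 14 2-{[2-(benzyloxy)-5-(6-methyl-4-oxo-4H-pyran-2-yl)phenyl]methyl}-6-(4-methoxyphenyl)-4H-pyran-4-one, via acylketene 12 (not isolated), via dihydropyranone cycloadduct 13 (not isolated)
Conditions: 11 (4 equiv), toluene, 110 °C; then p-TsOH·H2O (cat.), rt
Reagents that add atoms: none
Why: retro-[4+2] loss of acetone gives the acylketene, which adds the electron-rich enol ether in a hetero-Diels–Alder reaction (ketene carbon to the CH2 terminus, acyl oxygen to the acetal carbon); acid-catalysed loss of methanol from racemic 13 gives the γ-pyranone.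

Step 7
Reactants: 14 2-{[2-(benzyloxy)-5-(6-methyl-4-oxo-4H-pyran-2-yl)phenyl]methyl}-6-(4-methoxyphenyl)-4H-pyran-4-one; 15 malonyl dichloride
Product: 18 8-[2-(benzyloxy)-5-(5,7-dihydroxy-4-oxo-4H-chromen-2-yl)phenyl]-5,7-dihydroxy-2-(4-methoxyphenyl)-4H-chromen-4-one, via bis(silyl dienol ether) 16 (not isolated), via bis(β-keto acid chloride) 17 (not isolated)
Conditions: TMSOTf (2.4 equiv), Et3N (2.2 equiv), CH2Cl2, 0 °C; then 15 (2.2 equiv), high dilution, −78 °C to rt, then 40 °C; aq. NaHCO3–MeOH work-up
Reagents that add atoms: malonyl dichloride (second molecule of 15), ClC(=O)CC(=O)Cl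
Why: Proposed new method: twofold C,C-[3+3] annulation of alkyl-4-pyranones with malonyl dichloride, one molecule of 15 being built into each pyranone and two in all. TMSOTf silylates each pyranone carbonyl oxygen to a 4-silyloxypyrylium ion, whose lateral C–H (the methyl group of unit 1, the benzylic CH2 of unit 2) is then acidic enough for Et3N, giving the bis(2-alkylidene-4-silyloxy-2H-pyran) 16. In 16 the exocyclic carbon is the terminus of an enol ether (O1–C=C) and of a vinylogous silyl enol ether, so it is the most nucleophilic site and is acylated by 15 with loss of Me3SiCl, which restores the pyranone and gives 17. 17 enolises towards the lateral carbon, and in this dienol, or in the acylketene formed from it by loss of HCl, the acyl carbon lies over the pyranone CH next to the alkyl-bearing carbon (the later C4a and C4a''), so that each ring A closes by 6-exo-trig acylation or by 6π electrocyclisation of the dienylketene and then tautomerises to the phenol, driven by aromatisation. The closest known reaction type is the malonyl dichloride annulation of enol ethers and silyl enol ethers (C-acylation followed by ring closure, as in the 4-hydroxy-2-pyranone synthesis and in the C,C-closure of the Effenberger cyclisation); the O-closure that normally competes is not available, since the oxygen in the usual position is the dicoordinate pyranone ring oxygen and the enol oxygen of the new ketone could only close a four-membered ring. No stereocentre is formed, and the benzylic stereocentre of racemic 17 is lost on aromatisation. The step needs acylation at the lateral carbon and at the neighbouring ring CH, not at the other pyranone CH (the later C3 and C3'') or at C2' of ring B of unit 1: the later C3 receives donation from the ring oxygen only and cannot lead to a six-membered ring, and C2' is meta to the benzyloxy group and ortho to the electron-poor pyranonyl group. The aryl group can only end on C8'', because the lateral carbon is bonded to the pyranone carbon that carries the ring oxygen.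

Step 8
Reactants: 18 8-[2-(benzyloxy)-5-(5,7-dihydroxy-4-oxo-4H-chromen-2-yl)phenyl]-5,7-dihydroxy-2-(4-methoxyphenyl)-4H-chromen-4-one
Product: 19 8-[2-(benzyloxy)-5-(5-hydroxy-7-methoxy-4-oxo-4H-chromen-2-yl)phenyl]-5-hydroxy-7-methoxy-2-(4-methoxyphenyl)-4H-chromen-4-one
Conditions: MeI (2.2 equiv), K2CO3 (2.2 equiv), acetone, 40 °C
Reagents that add atoms: iodomethane, CI
Why: Williamson methylation of the two acidic, non-chelated hydroxyls O7 and O7'', one methyl group each; O5 and O5'' are held in hydrogen bonds to C4=O and C4''=O and should not react with a limited amount of base and MeI.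

Step 9
Reactants: 19 8-[2-(benzyloxy)-5-(5-hydroxy-7-methoxy-4-oxo-4H-chromen-2-yl)phenyl]-5-hydroxy-7-methoxy-2-(4-methoxyphenyl)-4H-chromen-4-one
Product: 20 heveaflavone, 5-hydroxy-8-[2-hydroxy-5-(5-hydroxy-7-methoxy-4-oxo-4H-chromen-2-yl)phenyl]-7-methoxy-2-(4-methoxyphenyl)-4H-chromen-4-one
Conditions: H2 (1 atm), Pd/C (10% palladium on carbon), THF–MeOH, rt
Reagents that add atoms: none
Why: hydrogenolysis of the benzyl ether; the methyl ethers and the chromone double bonds should survive under these mild conditions.

## Compound list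

1 | methyl 3-bromo-4-hydroxybenzoate | COC(=O)c1ccc(O)c(Br)c1 | starting material
2 | methyl 4-(benzyloxy)-3-bromobenzoate | COC(=O)c1ccc(OCc2ccccc2)c(Br)c1 | intermediate
3 | pentane-2,4-dione | CC(=O)CC(C)=O | starting material
4 | 1,3-dilithio pentane-2,4-dione (dianion) | [Li+].[Li+].[CH2-]C(=O)[CH-]C(C)=O | intermediate (not isolated)
5 | 1-[4-(benzyloxy)-3-bromophenyl]hexane-1,3,5-trione | CC(=O)CC(=O)CC(=O)c1ccc(OCc2ccccc2)c(Br)c1 | intermediate
6 | 2-[4-(benzyloxy)-3-bromophenyl]-6-methyl-4H-pyran-4-one | Cc1cc(=O)cc(-c2ccc(OCc3ccccc3)c(Br)c2)o1 | intermediate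
7 | 2,2,6-trimethyl-4H-1,3-dioxin-4-one | CC1=CC(=O)OC(C)(C)O1 | starting material
8 | lithium 2,2-dimethyl-4-methylidene-4H-1,3-dioxin-6-olate | [Li+].C=C1C=C([O-])OC(C)(C)O1 | intermediate (not isolated)
9 | [(2,2-dimethyl-4-methylidene-4H-1,3-dioxin-6-yl)oxy]trimethylsilane | C=C1C=C(O[Si](C)(C)C)OC(C)(C)O1 | intermediate
10 | 6-{[2-(benzyloxy)-5-(6-methyl-4-oxo-4H-pyran-2-yl)phenyl]methyl}-2,2-dimethyl-4H-1,3-dioxin-4-one | CC1(C)OC(=O)C=C(Cc2cc(-c3cc(=O)cc(C)o3)ccc2OCc4ccccc4)O1 | intermediate
11 | 1-methoxy-4-(1-methoxyethenyl)benzene | C=C(OC)c1ccc(OC)cc1 | starting material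
12 | 4-[2-(benzyloxy)-5-(6-methyl-4-oxo-4H-pyran-2-yl)phenyl]-3-oxobut-1-en-1-one (acylketene) | O=C=CC(=O)Cc1cc(-c2cc(=O)cc(C)o2)ccc1OCc3ccccc3 | intermediate (not isolated)
13 | 6-{[2-(benzyloxy)-5-(6-methyl-4-oxo-4H-pyran-2-yl)phenyl]methyl}-2-methoxy-2-(4-methoxyphenyl)-2,3-dihydro-4H-pyran-4-one (racemic) | COc1ccc(C2(OC)CC(=O)C=C(Cc3cc(-c4cc(=O)cc(C)o4)ccc3OCc5ccccc5)O2)cc1 | intermediate (not isolated)
14 | 2-{[2-(benzyloxy)-5-(6-methyl-4-oxo-4H-pyran-2-yl)phenyl]methyl}-6-(4-methoxyphenyl)-4H-pyran-4-one | COc1ccc(-c2cc(=O)cc(Cc3cc(-c4cc(=O)cc(C)o4)ccc3OCc5ccccc5)o2)cc1 | intermediate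
15 | malonyl dichloride | ClC(=O)CC(=O)Cl | starting material
16 | bis(silyl dienol ether) of 14: 2-(4-methoxyphenyl)-6-(arylmethylidene)-4-(trimethylsilyloxy)-6H-pyran with a 6-methylidene-4-(trimethylsilyloxy)-6H-pyran-2-yl group on the aryl ring (double bond geometry not controlled, of no consequence) | COc1ccc(C2=CC(O[Si](C)(C)C)=CC(=Cc3cc(C4=CC(O[Si](C)(C)C)=CC(=C)O4)ccc3OCc5ccccc5)O2)cc1 | intermediate (not isolated)
17 | bis(β-keto acid chloride): 4-[2-(benzyloxy)-5-{6-(4-chloro-2,4-dioxobutyl)-4-oxo-4H-pyran-2-yl}phenyl]-4-[6-(4-methoxyphenyl)-4-oxo-4H-pyran-2-yl]-3-oxobutanoyl chloride (racemic) | COc1ccc(-c2cc(=O)cc(C(C(=O)CC(=O)Cl)c3cc(-c4cc(=O)cc(CC(=O)CC(=O)Cl)o4)ccc3OCc5ccccc5)o2)cc1 | intermediate (not isolated)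
18 | 8-[2-(benzyloxy)-5-(5,7-dihydroxy-4-oxo-4H-chromen-2-yl)phenyl]-5,7-dihydroxy-2-(4-methoxyphenyl)-4H-chromen-4-one | COc1ccc(-c2cc(=O)c3c(O)cc(O)c(-c4cc(-c5cc(=O)c6c(O)cc(O)cc6o5)ccc4OCc7ccccc7)c3o2)cc1 | intermediate
19 | 8-[2-(benzyloxy)-5-(5-hydroxy-7-methoxy-4-oxo-4H-chromen-2-yl)phenyl]-5-hydroxy-7-methoxy-2-(4-methoxyphenyl)-4H-chromen-4-one | COc1ccc(-c2cc(=O)c3c(O)cc(OC)c(-c4cc(-c5cc(=O)c6c(O)cc(OC)cc6o5)ccc4OCc7ccccc7)c3o2)cc1 | intermediate
20 | heveaflavone | COc1ccc(-c2cc(=O)c3c(O)cc(OC)c(-c4cc(-c5cc(=O)c6c(O)cc(OC)cc6o5)ccc4O)c3o2)cc1 | target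

## Step count and risks

Total step count: 9. Longest linear sequence: 8 (steps 1, 2, 3, 5, 6, 7, 8, 9; step 4 prepares the reagent 9).

**Step 7 (key step, Proposed new method).** Most likely to go wrong: acylation at the other pyranone CH (the later C3 or C3'') or at the silyloxy oxygen without ring closure, and chain growth through intermolecular attack of the second acid chloride, because ring closure needs the dienol or acylketene form while any bimolecular path is open at once. Closure may also stall on the more crowded benzylic arm, which would leave one ring A unbuilt. The fallback uses known chemistry and gives up the ring construction in favour of joining two finished chromones. It sets out from 2. Crossed Claisen condensation with commercial 1-(2-hydroxy-4,6-dimethoxyphenyl)ethanone (NaH, THF, reflux) gives 1-[4-(benzyloxy)-3-bromophenyl]-3-(2-hydroxy-4,6-dimethoxyphenyl)propane-1,3-dione F1. Acid-catalysed cyclodehydration gives 2-[4-(benzyloxy)-3-bromophenyl]-5,7-dimethoxy-4H-chromen-4-one F2. Miyaura borylation (bis(pinacolato)diboron, PdCl2(dppf), KOAc) gives 2-[4-(benzyloxy)-3-(4,4,5,5-tetramethyl-1,3,2-dioxaborolan-2-yl)phenyl]-5,7-dimethoxy-4H-chromen-4-one F3. Iodination of commercial 5,7-dimethoxy-2-(4-methoxyphenyl)-4H-chromen-4-one (I2, CF3CO2Ag) gives 8-iodo-5,7-dimethoxy-2-(4-methoxyphenyl)-4H-chromen-4-one F4. Suzuki–Miyaura coupling of F3 and F4 (Pd(PPh3)4, K2CO3, DMF–water) gives 8-[2-(benzyloxy)-5-(5,7-dimethoxy-4-oxo-4H-chromen-2-yl)phenyl]-5,7-dimethoxy-2-(4-methoxyphenyl)-4H-chromen-4-one F5. BCl3 (CH2Cl2, −78 to 0 °C) cleaves the two chelated peri methyl ethers and the benzyl ether, and the fallback comes back to the route at 20.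

**Step 5.** Most likely to go wrong: arylation at the ring carbon (α) instead of the terminal carbon of the dienolate, a second arylation at the doubly activated CH2 of 10, and loss of the silyl group by proton transfer from the pyranone methyl group before transmetalation. The fallback sets out from 6. Palladium-catalysed α-arylation with the Reformatsky reagent (2-tert-butoxy-2-oxoethyl)zinc bromide gives tert-butyl 2-[2-(benzyloxy)-5-(6-methyl-4-oxo-4H-pyran-2-yl)phenyl]acetate F6. Trifluoroacetic acid gives 2-[2-(benzyloxy)-5-(6-methyl-4-oxo-4H-pyran-2-yl)phenyl]acetic acid F7. Acylation of Meldrum's acid (DCC, DMAP) gives 5-{2-[2-(benzyloxy)-5-(6-methyl-4-oxo-4H-pyran-2-yl)phenyl]-1-hydroxyethylidene}-2,2-dimethyl-1,3-dioxane-4,6-dione F8. Heating F8 in toluene with acetone traps the acylketene as the dioxinone, and the fallback comes back to the route at 10.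

**Step 6.** Most likely to go wrong: dimerisation of the acylketene, its cyclisation onto C2' of the neighbouring benzene ring, or acid-induced decomposition of the enol ether before it is trapped, because the [4+2] addition is bimolecular and the other paths are not. The fallback replaces the cycloaddition by an ionic triketone synthesis and sets out from 6. α-Arylation with the zinc enolate made from 2-bromo-N-methoxy-N-methylacetamide gives 2-[2-(benzyloxy)-5-(6-methyl-4-oxo-4H-pyran-2-yl)phenyl]-N-methoxy-N-methylacetamide F9. Acylation of the 1,3-dianion of commercial 1-(4-methoxyphenyl)butane-1,3-dione gives 1-[2-(benzyloxy)-5-(6-methyl-4-oxo-4H-pyran-2-yl)phenyl]-6-(4-methoxyphenyl)hexane-2,4,6-trione F10. Acid-catalysed cyclodehydration then comes back to the route at 14.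

**Step 8.** Most likely to go wrong: incomplete methylation of the crowded O7'' next to the aryl group, or over-methylation at a peri-hydroxyl once the base is no longer limiting. The fallback reverses the logic: it methylates everything and then removes the chelated methyl groups. It sets out from 18. Exhaustive methylation (Me2SO4 in excess, K2CO3, acetone, reflux) gives 8-[2-(benzyloxy)-5-(5,7-dimethoxy-4-oxo-4H-chromen-2-yl)phenyl]-5,7-dimethoxy-2-(4-methoxyphenyl)-4H-chromen-4-one F11. BCl3 then cleaves the two peri methyl ethers by chelation control together with the benzyl ether, and the fallback comes back to the route at 20.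

## Further compounds

F1 | step 7 | 1-[4-(benzyloxy)-3-bromophenyl]-3-(2-hydroxy-4,6-dimethoxyphenyl)propane-1,3-dione | COc1cc(O)c(C(=O)CC(=O)c2ccc(OCc3ccccc3)c(Br)c2)c(OC)c1
F2 | step 7 | 2-[4-(benzyloxy)-3-bromophenyl]-5,7-dimethoxy-4H-chromen-4-one | COc1cc(OC)c2c(=O)cc(-c3ccc(OCc4ccccc4)c(Br)c3)oc2c1
F3 | step 7 | 2-[4-(benzyloxy)-3-(4,4,5,5-tetramethyl-1,3,2-dioxaborolan-2-yl)phenyl]-5,7-dimethoxy-4H-chromen-4-one | COc1cc(OC)c2c(=O)cc(-c3ccc(OCc4ccccc4)c(B5OC(C)(C)C(C)(C)O5)c3)oc2c1
F4 | step 7 | 8-iodo-5,7-dimethoxy-2-(4-methoxyphenyl)-4H-chromen-4-one | COc1ccc(-c2cc(=O)c3c(OC)cc(OC)c(I)c3o2)cc1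
F5 | step 7 | 8-[2-(benzyloxy)-5-(5,7-dimethoxy-4-oxo-4H-chromen-2-yl)phenyl]-5,7-dimethoxy-2-(4-methoxyphenyl)-4H-chromen-4-one | COc1ccc(-c2cc(=O)c3c(OC)cc(OC)c(-c4cc(-c5cc(=O)c6c(OC)cc(OC)cc6o5)ccc4OCc7ccccc7)c3o2)cc1
F6 | step 5 | tert-butyl 2-[2-(benzyloxy)-5-(6-methyl-4-oxo-4H-pyran-2-yl)phenyl]acetate | Cc1cc(=O)cc(-c2ccc(OCc3ccccc3)c(CC(=O)OC(C)(C)C)c2)o1
F7 | step 5 | 2-[2-(benzyloxy)-5-(6-methyl-4-oxo-4H-pyran-2-yl)phenyl]acetic acid | Cc1cc(=O)cc(-c2ccc(OCc3ccccc3)c(CC(=O)O)c2)o1
F8 | step 5 | 5-{2-[2-(benzyloxy)-5-(6-methyl-4-oxo-4H-pyran-2-yl)phenyl]-1-hydroxyethylidene}-2,2-dimethyl-1,3-dioxane-4,6-dione | Cc1cc(=O)cc(-c2ccc(OCc3ccccc3)c(CC(O)=C4C(=O)OC(C)(C)OC4=O)c2)o1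
F9 | step 6 | 2-[2-(benzyloxy)-5-(6-methyl-4-oxo-4H-pyran-2-yl)phenyl]-N-methoxy-N-methylacetamide | Cc1cc(=O)cc(-c2ccc(OCc3ccccc3)c(CC(=O)N(C)OC)c2)o1
F10 | step 6 | 1-[2-(benzyloxy)-5-(6-methyl-4-oxo-4H-pyran-2-yl)phenyl]-6-(4-methoxyphenyl)hexane-2,4,6-trione | COc1ccc(C(=O)CC(=O)CC(=O)Cc2cc(-c3cc(=O)cc(C)o3)ccc2OCc4ccccc4)cc1
F11 | step 8 | 8-[2-(benzyloxy)-5-(5,7-dimethoxy-4-oxo-4H-chromen-2-yl)phenyl]-5,7-dimethoxy-2-(4-methoxyphenyl)-4H-chromen-4-one | COc1ccc(-c2cc(=O)c3c(OC)cc(OC)c(-c4cc(-c5cc(=O)c6c(OC)cc(OC)cc6o5)ccc4OCc7ccccc7)c3o2)cc1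
A1 | alternative 1 | 8-iodo-5,7-dimethoxy-2-(4-methoxyphenyl)-4H-chromen-4-one | COc1ccc(-c2cc(=O)c3c(OC)cc(OC)c(I)c3o2)cc1
A2 | alternative 1 | 5,7-dimethoxy-2-[4-(propan-2-yloxy)-3-(4,4,5,5-tetramethyl-1,3,2-dioxaborolan-2-yl)phenyl]-4H-chromen-4-one | COc1cc(OC)c2c(=O)cc(-c3ccc(OC(C)C)c(B4OC(C)(C)C(C)(C)O4)c3)oc2c1
A3 | alternative 1 | 8-[5-(5,7-dimethoxy-4-oxo-4H-chromen-2-yl)-2-(propan-2-yloxy)phenyl]-5,7-dimethoxy-2-(4-methoxyphenyl)-4H-chromen-4-one | COc1ccc(-c2cc(=O)c3c(OC)cc(OC)c(-c4cc(-c5cc(=O)c6c(OC)cc(OC)cc6o5)ccc4OC(C)C)c3o2)cc1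
A4 | alternative 2 | genkwanin, 5-hydroxy-2-(4-hydroxyphenyl)-7-methoxy-4H-chromen-4-one | COc1cc(O)c2c(=O)cc(-c3ccc(O)cc3)oc2c1
A5 | alternative 2 | 5-hydroxy-7-methoxy-2-(4-methoxyphenyl)-4H-chromen-4-one | COc1ccc(-c2cc(=O)c3c(O)cc(OC)cc3o2)cc1
A6 | alternative 3 | methyl 4-(benzyloxy)-3-(methoxyethynyl)benzoate | COC#Cc1cc(C(=O)OC)ccc1OCc2ccccc2
A7 | alternative 3 | 3-ethoxycyclobut-2-en-1-one | CCOC1=CC(=O)C1
A8 | alternative 3 | methyl 4-(benzyloxy)-3-(4-ethoxy-2-hydroxy-6-methoxyphenyl)benzoate | CCOc1cc(O)c(-c2cc(C(=O)OC)ccc2OCc3ccccc3)c(OC)c1
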